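**Retrosynthetic overview**
1. The butyl chain is labelled C1 (diaryl carbon) to C4. The C1–(4-hydroxyphenyl) bond is cut last. Anodic, DDQ-mediated dehydrogenation of the benzylic CH2 next to the trihydroxyaryl ring gives an o-quinone methide, which takes its aryl group from 4-hydroxyphenylboronic acid. The aryl group that arrives last adds anti to the large C3 branch, so the phloroglucinol ring must already be on C1.
2. The C1–phloroglucinol ring bond comes from reductive Friedel–Crafts alkylation of the dihydrochalcone (phloroglucinol + 3-(4-methoxyphenyl)propanoic acid) with (2R,3S)-4-(4-hydroxyphenyl)-2,3-dimethylbutanal.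
3. The C4–aryl bond comes from Negishi coupling of the iodo ester obtained by opening trans-2,3-dimethyl-γ-butyrolactone.
4. C2 comes from trans-selective enolate methylation of bought (R)-β-methyl-γ-butyrolactone, whose stereocentre becomes C3.
5. No ring is built. The three benzene rings and the lactone ring are bought, and the lactone ring is opened in step 3.

Assumption: (R)-4-methyldihydrofuran-2(3H)-one of at least 98% ee is taken as an inexpensive catalogue chiral building block.

**Step 1**
Reactants: 1 phloroglucinol; 2 3-(4-methoxyphenyl)propanoic acid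
Product: 3 1-(2,4,6-trihydroxyphenyl)-3-(4-methoxyphenyl)propan-1-one
Conditions: BF3·OEt2 (neat), 85 °C, 2 h; aq. NaOAc work-up
Reagents that add atoms: none
Why: BF3-promoted Friedel–Crafts acylation of the very electron-rich ring stops after one acyl group because the chelated ketone deactivates the ring, and no stereocentre is involved.

**Step 2**
Reactants: 4 (R)-4-methyldihydrofuran-2(3H)-one
Product: 6 (3R,4R)-3,4-dimethyldihydrofuran-2(3H)-one, via lithium enolate 5 (not isolated)
Conditions: LiN(iPr)2 (1.05 equiv), THF, −78 °C; MeI (1.5 equiv), −78 to −40 °C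
Reagents that add atoms: iodomethane, CI
Why: In this kinetic lactone enolate alkylation MeI approaches the flat enolate on the face opposite the bought C4 methyl group, which sets the new centre as 3R (trans, about 10:1, cis isomer removed by chromatography).

**Step 3**
Reactants: 6 (3R,4R)-3,4-dimethyldihydrofuran-2(3H)-one
Product: 8 ethyl (2R,3R)-4-iodo-2,3-dimethylbutanoate, via silyl ester 7 (not isolated)
Conditions: Me3SiI (1.2 equiv), CH2Cl2, 0 °C to rt; then EtOH, rt
Reagents that add atoms: iodotrimethylsilane, C[Si](C)(C)I; ethanol, CCO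
Why: Silyl-activated SN2 opening of the lactone by iodide at the primary O–CH2 carbon, followed by alcoholysis of the silyl ester, touches neither stereocentre.

**Step 4**
Reactants: 8 ethyl (2R,3R)-4-iodo-2,3-dimethylbutanoate; 9 (4-bromophenoxy)trimethylsilane
Product: 12 ethyl (2R,3S)-4-(4-hydroxyphenyl)-2,3-dimethylbutanoate, via alkylzinc iodide 10 (not isolated), via aryl silyl ether 11 (not isolated)
Conditions: Zn dust, LiCl, THF, 35 °C; then 9, Pd(OAc)2 (2 mol %), SPhos (4 mol %), THF, 40 °C; 1 M HCl/MeOH work-up
Reagents that add atoms: none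
Why: In this Negishi coupling zinc inserts into the primary C–I bond, the ester-tolerant alkylzinc couples at the CH2 carbon without touching C2 or C3 (the C3 descriptor changes only through priorities), and the labile aryl silyl ether is cleaved in the acidic work-up.

**Step 5**
Reactants: 12 ethyl (2R,3S)-4-(4-hydroxyphenyl)-2,3-dimethylbutanoate
Product: 13 (2R,3S)-4-(4-hydroxyphenyl)-2,3-dimethylbutanal
Conditions: iBu2AlH (2.3 equiv), CH2Cl2, −78 °C; MeOH quench at −78 °C; aq. KNaC4H4O6 (potassium sodium tartrate); used at once
Reagents that add atoms: none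
Why: In this partial ester reduction the first hydride is consumed by the phenol, the aluminium hemiacetal is stable at −78 °C and collapses to the aldehyde only on quench, and the cold neutral work-up keeps the α-centre C2.

**Step 6**
Reactants: 3 1-(2,4,6-trihydroxyphenyl)-3-(4-methoxyphenyl)propan-1-one (1.5 equiv); 13 (2R,3S)-4-(4-hydroxyphenyl)-2,3-dimethylbutanal
Product: 15 1-{2,4,6-trihydroxy-3-[(2S,3S)-4-(4-hydroxyphenyl)-2,3-dimethylbutyl]phenyl}-3-(4-methoxyphenyl)propan-1-one, via benzylic alcohol 14 (not isolated)
Conditions: CF3CO2H/CH2Cl2 1:4, Et3SiH (3 equiv), −20 to 0 °C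
Reagents that add atoms: none
Why: In this reductive Friedel–Crafts alkylation (hydroxyalkylation, then ionic hydrogenation) the free ring position of 3 attacks the protonated aldehyde and the strongly stabilised benzylic cation is captured irreversibly by the silane, while the chelated ketone is too poor an electrophile to be reduced in the cold; no new stereocentre forms and C2 changes descriptor only through priorities.

**Step 7**
Reactants: 15 1-{2,4,6-trihydroxy-3-[(2S,3S)-4-(4-hydroxyphenyl)-2,3-dimethylbutyl]phenyl}-3-(4-methoxyphenyl)propan-1-one; 16 4-hydroxyphenylboronic acid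
Product: 19 1-{2,4,6-trihydroxy-3-[(1R,2R,3S)-1,4-bis(4-hydroxyphenyl)-2,3-dimethylbutyl]phenyl}-3-(4-methoxyphenyl)propan-1-one, via o-quinone methide 17 (not isolated), via boron ate complex 18 (not isolated)
Conditions: 16 (3 equiv), DDQ (15 mol %), Bu4NPF6 (0.1 M), MeCN/(CF3)2CHOH 9:1, undivided cell, reticulated vitreous carbon anode held at +0.8 V vs Ag/AgCl, small Pt-wire cathode (H2 evolution), 2.2 F/mol, −20 °C; aq. work-up
Reagents that add atoms: none
Why: Proposed new method: anodically recycled DDQ removes a hydride from the most electron-rich benzylic CH2 (the one on the trihydroxyaryl ring, well below the potential at which any phenol or the anisole ring is oxidised) to give 17, whose carbonyl oxygen binds 16 so that the 4-hydroxyphenyl group shifts from boron to C1 through a six-membered array (Petasis-type 1,4-transfer) on the face opposite the large CH(CH3)CH2Ar branch, while C2–H lies in the ring plane to relieve A(1,3) strain against the ortho oxygen, which places the incoming aryl group on the side of the C2 methyl group and gives 1R (expected dr about 5:1 or better, minor epimer removed by chromatography); the closest known reaction types are the DDQ-mediated anodic generation of o-quinone methides from alkylphloroglucinols for hetero-Diels–Alder trapping and the thermal addition of aryl boronates to o-quinone methides.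

**Compound list**
1 | phloroglucinol | Oc1cc(O)cc(O)c1 | starting material
2 | 3-(4-methoxyphenyl)propanoic acid | COc1ccc(CCC(=O)O)cc1 | starting material
3 | 1-(2,4,6-trihydroxyphenyl)-3-(4-methoxyphenyl)propan-1-one | COc1ccc(CCC(=O)c2c(O)cc(O)cc2O)cc1 | intermediate
4 | (R)-4-methyldihydrofuran-2(3H)-one | O=C1C[C@@H](C)CO1 | starting material
5 | lithium enolate of 4 | [Li]OC1=C[C@@H](C)CO1 | intermediate
6 | (3R,4R)-3,4-dimethyldihydrofuran-2(3H)-one | O=C1[C@H](C)[C@@H](C)CO1 | intermediate
7 | trimethylsilyl (2R,3R)-4-iodo-2,3-dimethylbutanoate | C[Si](C)(C)OC(=O)[C@H](C)[C@@H](C)CI | intermediate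
8 | ethyl (2R,3R)-4-iodo-2,3-dimethylbutanoate | CCOC(=O)[C@H](C)[C@@H](C)CI | intermediate
9 | (4-bromophenoxy)trimethylsilane | C[Si](C)(C)Oc1ccc(Br)cc1 | starting material
10 | [(2R,3R)-4-ethoxy-2,3-dimethyl-4-oxobutyl]zinc iodide | CCOC(=O)[C@H](C)[C@@H](C)C[Zn]I | intermediate
11 | ethyl (2R,3S)-2,3-dimethyl-4-[4-(trimethylsilyloxy)phenyl]butanoate | CCOC(=O)[C@H](C)[C@@H](C)Cc1ccc(O[Si](C)(C)C)cc1 | intermediate
12 | ethyl (2R,3S)-4-(4-hydroxyphenyl)-2,3-dimethylbutanoate | CCOC(=O)[C@H](C)[C@@H](C)Cc1ccc(O)cc1 | intermediate
13 | (2R,3S)-4-(4-hydroxyphenyl)-2,3-dimethylbutanal | O=C[C@H](C)[C@@H](C)Cc1ccc(O)cc1 | intermediate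
14 | 1-{2,4,6-trihydroxy-3-[(2R,3S)-1-hydroxy-4-(4-hydroxyphenyl)-2,3-dimethylbutyl]phenyl}-3-(4-methoxyphenyl)propan-1-one (both C1 epimers) | COc1ccc(CCC(=O)c2c(O)cc(O)c(C(O)[C@H](C)[C@@H](C)Cc3ccc(O)cc3)c2O)cc1 | intermediate
15 | 1-{2,4,6-trihydroxy-3-[(2S,3S)-4-(4-hydroxyphenyl)-2,3-dimethylbutyl]phenyl}-3-(4-methoxyphenyl)propan-1-one | COc1ccc(CCC(=O)c2c(O)cc(O)c(C[C@H](C)[C@@H](C)Cc3ccc(O)cc3)c2O)cc1 | intermediate
16 | 4-hydroxyphenylboronic acid | OB(O)c1ccc(O)cc1 | starting material
17 | o-quinone methide of 15, with a (2R,3S)-4-(4-hydroxyphenyl)-2,3-dimethylbutylidene group on the dienone ring (alkene geometry not fixed) | COc1ccc(CCC(=O)C2=C(O)C(=C[C@H](C)[C@@H](C)Cc3ccc(O)cc3)C(=O)C=C2O)cc1 | intermediate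
18 | adduct of 16 on the carbonyl oxygen of 17 (zwitterionic boron ate complex) | COc1ccc(CCC(=O)C2=C(O)C(=C[C@H](C)[C@@H](C)Cc3ccc(O)cc3)C(=[O+][B-](O)(O)c3ccc(O)cc3)C=C2O)cc1 | intermediate
19 | 1-{2,4,6-trihydroxy-3-[(1R,2R,3S)-1,4-bis(4-hydroxyphenyl)-2,3-dimethylbutyl]phenyl}-3-(4-methoxyphenyl)propan-1-one (CNP0193401.1) | COc1ccc(CCC(=O)c2c(O)cc(O)c([C@@H](c3ccc(O)cc3)[C@H](C)[C@@H](C)Cc3ccc(O)cc3)c2O)cc1 | target

**Step count**
Total step count: 7. Longest linear sequence: 6 steps (steps 2 to 7, from 4 to 19).

**Steps most likely to fail**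

Step 7, the proposed new step, has four risks:
- Quinone methide 17 can tautomerise to the vinylphenol, which would erase C2.
- Compound 17 can be attacked by the free ring position of a second molecule of 15.
- Boronic acid 16 can suffer protodeboronation or oxidation.
- The facial selectivity at C1 may be only moderate.

The fallback uses known chemistry, sets out from 15 and comes back at 19. Stoichiometric DDQ in CH2Cl2/EtOH at 0 °C oxidises the same benzylic CH2, and ethanol traps the quinone methide as the benzylic ethyl ether F1, which is isolated. Heating it with 16 and catalytic 2,2'-biphenol in toluene at 60–80 °C releases the o-quinone methide thermally from the 2-(1-alkoxyalkyl)phenol. The boronate then adds 1,4 (a known reaction class) under the same A(1,3) control to give 19.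

Step 6 has three risks:
- The silane may reduce the aldehyde, or slowly the ketone, before the ring attacks.
- Two rings may add to one aldehyde.
- The cation may lose C2–H and scramble C2.

The fallback sets out from 3 and 13 and comes back at 15. Thiophenol with catalytic CF3CO2H in CH2Cl2 at 0 °C captures the cation far faster than a silane and gives the benzylic phenyl sulfide F2. The C–S bond of F2 is then cleaved by a radical chain (Bu3SnH, AIBN, toluene, 80 °C), so the reduction no longer passes through a cation next to C2.

Step 5 risks over-reduction to the alcohol and epimerisation of the α-branched aldehyde during work-up. The fallback sets out from 12 and comes back at 13. LiAlH4 in THF takes the ester all the way down to the primary alcohol F3, which can be purified and stored. A Parikh–Doering oxidation (SO3·pyridine, DMSO, Et3N, 0 °C), which tolerates the free phenol, makes 13 just before use.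

**Further compounds**
F1 | step 7 | 1-{3-[(2R,3S)-1-ethoxy-4-(4-hydroxyphenyl)-2,3-dimethylbutyl]-2,4,6-trihydroxyphenyl}-3-(4-methoxyphenyl)propan-1-one (both C1 epimers) | COc1ccc(CCC(=O)c2c(O)cc(O)c(C(OCC)[C@H](C)[C@@H](C)Cc3ccc(O)cc3)c2O)cc1
F2 | step 6 | 1-{2,4,6-trihydroxy-3-[(2R,3S)-4-(4-hydroxyphenyl)-2,3-dimethyl-1-(phenylsulfanyl)butyl]phenyl}-3-(4-methoxyphenyl)propan-1-one (both C1 epimers) | COc1ccc(CCC(=O)c2c(O)cc(O)c(C(Sc3ccccc3)[C@H](C)[C@@H](C)Cc3ccc(O)cc3)c2O)cc1
F3 | step 5 | 4-[(2S,3R)-4-hydroxy-2,3-dimethylbutyl]phenol | OC[C@H](C)[C@@H](C)Cc1ccc(O)cc1
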